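**Plan**

1. Tetralin numbering is used throughout. C1 bears the guaiacyl group, C2 and C3 bear the CH2OH groups, and C4 is the CH2. Ring A is C4a–C5(OMe)–C6(OMe)–C7(OH)–C8(H)–C8a.
2. Cuts: C1–C8a is taken back by a 1,2-shift to C1–C4a, which turns the six-membered carbocycle into the cyclopentane of a spiro[4.5]deca-6,9-dien-8-one. Then C1–C4a (phenolate para carbon plus p-quinone methide), C1–C2 (aldol) and C3–C4 (Stobbe) are cut, leaving an aldehyde, dimethyl succinate and vanillin.
3. Enabling feature: the C7 hydroxyl stands para to C4a, so ring A can exist as a 4,4-disubstituted cyclohexadienone with C4a as spiro atom. Of the two carbons flanking C4a, C8a carries H and C5 is blocked by OMe, so only one shift can end in an arene.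
4. Forward order: chain C4–C3–C2 (Stobbe), lactone, C1 added (aldol), five-membered spiro ring closed (step 10), then enlarged to the six-membered ring as ring A rearomatises (step 11).
5. Stereochemistry: C3 comes from Rh-catalysed asymmetric hydrogenation. C2 comes from attack on the lactone enolate anti to the C3 substituent. C1 comes from the reversible, trans-selective spirocyclisation and is carried over with retention in the shift.

Key step: step 11

Assumption: 1 is taken as a catalogue compound, and the antipode of Et-DuPHOS that gives the S acid is fixed by a test run (both antipodes are sold).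

**Route**

Step 1
Reactants: 1 4-hydroxy-2,3-dimethoxybenzaldehyde
Product: 2 4-(benzyloxy)-2,3-dimethoxybenzaldehyde
Conditions: BnBr, K2CO3, DMF, rt
Reagents that add atoms: benzyl bromide BrCc1ccccc1
Why: Williamson ether synthesis on the acidic para-formyl phenol gives a benzyl ether that should carry the phenol through the alkoxide-mediated Stobbe step.

Step 2
Reactants: 2 4-(benzyloxy)-2,3-dimethoxybenzaldehyde; 3 dimethyl succinate
Product: 4 (E)-4-[4-(benzyloxy)-2,3-dimethoxyphenyl]-3-(methoxycarbonyl)but-3-enoic acid
Conditions: NaOMe, MeOH, reflux; then aq HCl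
Reagents that add atoms: none
Why: Stobbe condensation (aldol, lactonisation to the paraconic ester, E1cB ring opening) forms C3=C4 and leaves the two carboxyl carbons differentiated as ester on C3 and free acid on the C2 arm.

Step 3
Reactants: 4 Stobbe half-ester
Product: 6 (3S)-4-(4-hydroxy-2,3-dimethoxyphenyl)-3-(methoxycarbonyl)butanoic acid, via benzyl ether 5 (not isolated)
Conditions: [Rh(cod)(Et-DuPHOS)]BF4 (cat.), NaOMe (cat.), H2 (6 bar), MeOH, rt; then 10% Pd/C, H2 (1 bar), rt
Reagents that add atoms: none
Why: Rh-bisphospholane asymmetric hydrogenation of a Stobbe-type itaconate half-ester, with olefin and CH2CO2 group chelated to Rh, should set C3 as S by catalyst control, and the Pd stage is a plain hydrogenolysis of the aryl benzyl ether.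

Step 4
Reactants: 6 phenolic half-ester
Product: 8 (4S)-4-(4-hydroxy-2,3-dimethoxybenzyl)dihydrofuran-2(3H)-one, via hydroxy acid 7 (not isolated)
Conditions: KOH (2 equiv), EtOH, 0 °C; CaCl2, NaBH4, EtOH, −10 °C to rt; then 2 M HCl, rt
Reagents that add atoms: none
Why: Calcium borohydride reduces the ester but not the carboxylate salt, and acidification lactonises the hydroxy acid, so the benzyl group ends at the β-carbon and C3 is not touched.

Step 5
Reactants: 8 phenolic lactone
Product: 9 (4S)-4-[4-(tert-butyldimethylsilyloxy)-2,3-dimethoxybenzyl]dihydrofuran-2(3H)-one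
Conditions: TBSCl, imidazole, DMF, rt
Reagents that add atoms: tert-butyldimethylsilyl chloride CC(C)(C)[Si](C)(C)Cl
Why: Standard phenol silylation installs on ring A a group that survives amide base and borohydride and can later be released by fluoride as a naked phenolate.

Step 6
Reactants: 10 vanillin
Product: 11 4-(tert-butyldimethylsilyloxy)-3-methoxybenzaldehyde
Conditions: TBSCl, imidazole, CH2Cl2, rt
Reagents that add atoms: tert-butyldimethylsilyl chloride CC(C)(C)[Si](C)(C)Cl
Why: The same phenol silylation gives the guaiacyl unit the fluoride-labile trigger needed for quinone methide release.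

Step 7
Reactants: 9 silyl lactone; 11 O-TBS-vanillin
Product: 12 (3R,4S)-3-{[4-(TBSO)-3-methoxyphenyl](hydroxy)methyl}-4-[4-(TBSO)-2,3-dimethoxybenzyl]dihydrofuran-2(3H)-one (both carbinol epimers)
Conditions: LDA, THF, −78 °C; then 11, −78 °C; AcOH quench
Reagents that add atoms: none
Why: In this lithium enolate aldol addition the aldehyde should approach the enolate face anti to the C3 benzyl group, setting C2 trans to C3, while the carbinol carbon C1 forms as an epimer mixture that does not matter because it becomes sp2 in step 10.

Step 8
Reactants: 12 aldol adduct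
Product: 13 (2S,3S)-2-{[4-(TBSO)-3-methoxyphenyl](hydroxy)methyl}-3-[4-(TBSO)-2,3-dimethoxybenzyl]butane-1,4-diol
Conditions: LiBH4, THF, 0 °C to rt
Reagents that add atoms: none
Why: Borohydride reduction of the lactone to the diol removes the acidifying carbonyl next to H-2 (which would divert the later quinone methide to a benzylidene lactone), spares the aryl silyl ethers and touches no stereocentre.

Step 9
Reactants: 13 triol
Product: 14 triacetate of 13
Conditions: Ac2O, pyridine, DMAP (cat.), CH2Cl2, 0 °C to rt
Reagents that add atoms: acetic anhydride CC(=O)OC(C)=O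
Why: DMAP-catalysed acylation installs with one reagent the leaving group at C1 and masks the two primary alcohols, which would otherwise trap the quinone methide as a tetrahydrofuran.

Step 10
Reactants: 14 triacetate
Product: 16 [(1R,2S,3S)-1-(4-hydroxy-3-methoxyphenyl)-6,7-dimethoxy-8-oxospiro[4.5]deca-6,9-diene-2,3-diyl]dimethyl diacetate (spiro centre undefined), via quinone methide 15 (not isolated)
Conditions: CsF (3 equiv), 4 Å MS, MeCN (0.005 M), 0 °C to rt; AcOH quench
Reagents that add atoms: none
Why: Proposed new method: fluoride strips both aryl silyl ethers, the guaiacyl phenolate expels the benzylic acetate (1,6-elimination, the usual fluoride-triggered entry to p-quinone methides), and the ring A phenolate adds through C4a to the exocyclic carbon C1 in a 5-exo-trig 1,6-addition that rearomatises the guaiacyl ring and dearomatises ring A; C4a is the only site that can reach C1, since C8a is meta to the oxide and unactivated, C8 would need a meta-bridged ring and the oxygen is out of reach; the closest known types are the Ar1(−)-5 para-C-alkylation of 4-(4-hydroxyphenyl)butyl sulfonates to spiro[4.5]decadienones and the 1,6-addition of soft carbon nucleophiles to p-quinone methides, and their union in one molecule is the new element; C1 should be set trans to the C2 substituent because the addition is reversible through the guaiacyl phenolate and the all-trans cyclopentane is the least crowded, and high dilution holds back intermolecular O-alkylation.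

Step 11
Reactants: 16 spirodienone diacetate
Product: 18 target (6S,7S,8R)-8-(4-hydroxy-3-methoxyphenyl)-6,7-bis(hydroxymethyl)-3,4-dimethoxy-5,6,7,8-tetrahydronaphthalen-2-ol, via tetralin diacetate 17 (not isolated)
Conditions: TFA, CH2Cl2, 0 °C; evaporate; HCl (1.25 M in MeOH), 40 °C
Reagents that add atoms: none
Why: TFA protonates the C7 carbonyl of the cross-conjugated dienone, the C1–C4a bond of the cyclopentane shifts suprafacially to the unsubstituted C8a (1,2-Wagner–Meerwein shift) to give an arenium ion stabilised by the para C6 OMe, loss of H-8a restores ring A, and methanolic HCl then transesterifies the two acetates. This is the dienone–phenol rearrangement, the standard fate in acid of spiro[4.5]deca-1,4-dien-3-ones, which give 5,6,7,8-tetrahydro-2-naphthols. The only ring made is the six-membered carbocycle, which arises by one-atom enlargement of the five-membered ring (C1–C4 plus C4a) through uptake of C8a and not by closure of a chain; if the shift runs stepwise through the ring-opened p-hydroxybenzyl cation, reclosure is 6-exo-trig at the quinone methide carbon and makes the same bond. No new stereocentre is created: C1 migrates with retention (or recloses to the all-equatorial 1,2-trans isomer in the stepwise variant), C2 and C3 are untouched, and the undefined spiro centre is erased. Two selectivities are needed: C1 (secondary, benzylic, backed by the p-hydroxyaryl donor) must migrate rather than the primary C4, and it must go to C8a–H rather than to C5, where the OMe group leaves no proton to lose, so a shift there is a reversible dead end.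

**Compound list**

1 | 4-hydroxy-2,3-dimethoxybenzaldehyde | O=Cc1ccc(O)c(OC)c1OC | starting material
2 | 4-(benzyloxy)-2,3-dimethoxybenzaldehyde | O=Cc1ccc(OCc2ccccc2)c(OC)c1OC | intermediate
3 | dimethyl succinate | COC(=O)CCC(=O)OC | starting material
4 | (E)-4-[4-(benzyloxy)-2,3-dimethoxyphenyl]-3-(methoxycarbonyl)but-3-enoic acid | COC(=O)/C(CC(=O)O)=C/c1ccc(OCc2ccccc2)c(OC)c1OC | intermediate
5 | (3S)-4-[4-(benzyloxy)-2,3-dimethoxyphenyl]-3-(methoxycarbonyl)butanoic acid (not isolated) | COC(=O)[C@H](CC(=O)O)Cc1ccc(OCc2ccccc2)c(OC)c1OC | intermediate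
6 | (3S)-4-(4-hydroxy-2,3-dimethoxyphenyl)-3-(methoxycarbonyl)butanoic acid | COC(=O)[C@H](CC(=O)O)Cc1ccc(O)c(OC)c1OC | intermediate
7 | (3S)-4-(4-hydroxy-2,3-dimethoxyphenyl)-3-(hydroxymethyl)butanoic acid (not isolated) | OC[C@H](CC(=O)O)Cc1ccc(O)c(OC)c1OC | intermediate
8 | (4S)-4-(4-hydroxy-2,3-dimethoxybenzyl)dihydrofuran-2(3H)-one | O=C1C[C@H](Cc2ccc(O)c(OC)c2OC)CO1 | intermediate
9 | (4S)-4-[4-(tert-butyldimethylsilyloxy)-2,3-dimethoxybenzyl]dihydrofuran-2(3H)-one | O=C1C[C@H](Cc2ccc(O[Si](C)(C)C(C)(C)C)c(OC)c2OC)CO1 | intermediate
10 | vanillin | COc1cc(C=O)ccc1O | starting material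
11 | 4-(tert-butyldimethylsilyloxy)-3-methoxybenzaldehyde | COc1cc(C=O)ccc1O[Si](C)(C)C(C)(C)C | intermediate
12 | (3R,4S)-trans aldol adduct, carbinol carbon as epimer mixture | O=C1OC[C@@H](Cc2ccc(O[Si](C)(C)C(C)(C)C)c(OC)c2OC)[C@@H]1C(O)c3ccc(O[Si](C)(C)C(C)(C)C)c(OC)c3 | intermediate
13 | (2S,3S)-triol, carbinol carbon as epimer mixture | OC[C@@H](Cc1ccc(O[Si](C)(C)C(C)(C)C)c(OC)c1OC)[C@@H](CO)C(O)c2ccc(O[Si](C)(C)C(C)(C)C)c(OC)c2 | intermediate
14 | (2S,3S)-triacetate of 13 | CC(=O)OC[C@@H](Cc1ccc(O[Si](C)(C)C(C)(C)C)c(OC)c1OC)[C@@H](COC(C)=O)C(OC(C)=O)c2ccc(O[Si](C)(C)C(C)(C)C)c(OC)c2 | intermediate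
15 | guaiacyl p-quinone methide with free ring A phenol, C2 and C3 unchanged (not isolated) | CC(=O)OC[C@@H](Cc1ccc(O)c(OC)c1OC)[C@@H](COC(C)=O)C=C2C=CC(=O)C(OC)=C2 | intermediate
16 | (1R,2S,3S)-spiro[4.5]deca-6,9-dien-8-one diacetate, all-trans cyclopentane, spiro centre undefined (both epimers productive) | O=C1C=CC2(C[C@H](COC(C)=O)[C@@H](COC(C)=O)[C@@H]2c3ccc(O)c(OC)c3)C(OC)=C1OC | intermediate
17 | (1R,2S,3S)-tetralin diacetate (not isolated) | COc1cc([C@@H]2c3cc(O)c(OC)c(OC)c3C[C@H](COC(C)=O)[C@H]2COC(C)=O)ccc1O | intermediate
18 | (6S,7S,8R)-8-(4-hydroxy-3-methoxyphenyl)-6,7-bis(hydroxymethyl)-3,4-dimethoxy-5,6,7,8-tetrahydronaphthalen-2-ol | COc1cc([C@@H]2c3cc(O)c(OC)c(OC)c3C[C@H](CO)[C@H]2CO)ccc1O | target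

**Count**

Total steps: 11. Longest linear sequence: 10 (steps 1–5 and 7–11).

**Steps most likely to fail**

Risk 1, step 10.
- What may go wrong: the quinone methide may tautomerise to the styrene by loss of H-2. It may be taken through oxygen by a second phenolate (oligomerisation). It may be hydrated by adventitious water before the hindered para carbon reaches it.
- Fallback (known chemistry, gives up the spiro detour): it sets out from 13 and comes back at 18. TFA in CH2Cl2 at 0 °C ionises the benzylic alcohol. After reversible capture by the C3 hydroxymethyl group, the cation is taken by C8a (para to the C6 OMe). This Friedel–Crafts closure is the usual acid cyclisation of 7-oxygenated dibenzylbutanediols, and it gives the bis-silyl tetralin diol F1. TBAF in THF then frees both phenols to give 18.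

Risk 2, step 11.
- What may go wrong: heterolysis of C1–C4a may outrun the shift, so the ring-opened cation is lost to elimination or intermolecular arylation. Part of the material may migrate through C4. The vinylogous ester at C5 may be cleaved by traces of water.
- Fallback: it sets out from 16 and comes back at 18. Ac2O in pyridine caps the guaiacyl phenol to give the spirodienone triacetate F2. Its migrating carbon no longer carries a free p-hydroxyaryl donor, so ring opening to the quinone methide is shut off. BF3·OEt2 in CH2Cl2 at −20 °C then drives a concerted 1,2-shift to the tetralin triacetate F3. K2CO3 in MeOH removes the three acetates to give 18.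

Risk 3, step 3.
- What may go wrong: the ortho methoxy group may disturb chelation and erode the facial selectivity of the hydrogenation, or slow it.
- Fallback: it sets out from 4 and comes back at 6. H2 over Pd/C in MeOH saturates the alkene and cleaves the benzyl ether to give the racemic half-ester F4. Classical resolution follows by crystallising the 1-phenylethylammonium salt of the S acid F5 (amine enantiomer chosen so that this acid's salt crystallises). Acidification then gives 6.

**Further compounds**

F1 | step 10 | (1R,2S,3S)-bis-TBS tetralin diol | COc1cc([C@@H]2c3cc(O[Si](C)(C)C(C)(C)C)c(OC)c(OC)c3C[C@H](CO)[C@H]2CO)ccc1O[Si](C)(C)C(C)(C)C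
F2 | step 11 | (1R,2S,3S)-spirodienone triacetate (guaiacyl O-acetate, spiro centre undefined) | O=C1C=CC2(C[C@H](COC(C)=O)[C@@H](COC(C)=O)[C@@H]2c3ccc(OC(C)=O)c(OC)c3)C(OC)=C1OC
F3 | step 11 | (1R,2S,3S)-tetralin triacetate with free C7 phenol | COc1cc([C@@H]2c3cc(O)c(OC)c(OC)c3C[C@H](COC(C)=O)[C@H]2COC(C)=O)ccc1OC(C)=O
F4 | step 3 | racemic 4-(4-hydroxy-2,3-dimethoxyphenyl)-3-(methoxycarbonyl)butanoic acid | COC(=O)C(CC(=O)O)Cc1ccc(O)c(OC)c1OC
F5 | step 3 | 1-phenylethylammonium salt of 6 (amine stereochemistry not shown) | COC(=O)[C@H](CC(=O)[O-])Cc1ccc(O)c(OC)c1OC.CC([NH3+])c1ccccc1
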